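**Plan**

- The target is a 5,7-dimethoxychroman-4-one (arene ring A; pyranone ring C with O1, C2, C3, C4) joined through spiro carbon C3 to a benzocyclobutene (ring D: C3–C9H2–C1'–C2'; arene ring B with methoxy groups on C3' and C4').
- The retrosynthesis cuts C4–C4a (Friedel–Crafts acylation of ring A), then O1–C2 (phenoxide opening of a spiro β-lactone), then the lactone C2–O bond (back to a methyl C–H), and last C9–C1' (methyl C–H arylation).
- Enabling feature: C9 of ring D and C2 of ring C are both CH2 groups on spiro carbon C3. Both can therefore be traced to the two enantiotopic methyl groups of a benzylic quaternary carbon on C2' of ring B, which sits between a bromide on C1' and the methoxy-bearing C3'.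
- Forward: ring B is brominated and gem-dimethylated, ring D closes first, the surviving methyl is oxidised into a transient β-lactone, the ring A phenoxide opens it, and ring C closes last.
- Stereochemistry: C3 is the only stereocentre. The chiral ligand on palladium sets it when one methyl group is selected, and as a quaternary, non-enolisable carbon it cannot be scrambled later.

Key step: step 3

Assumption: the sense of induction of the chiral phosphepine cannot be predicted for this new ring closure, so the route is written for the ligand antipode that delivers the (S)-configured cyclisation product, to be identified by running both antipodes once.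

**Step 1**
Reactants: 1 2-(2,3-dimethoxyphenyl)acetic acid
Product: 2 2-(6-bromo-2,3-dimethoxyphenyl)acetic acid
Conditions: NBS (1.05 equiv), MeCN, 0 °C to rt
Reagents that add atoms: N-bromosuccinimide, O=C1CCC(=O)N1Br
Why: Electrophilic aromatic bromination should go to C6, para to the 3-methoxy group, because that group lies in the ring plane whereas the 2-methoxy group is twisted out of conjugation by its two neighbours, the pattern known for 2,3-dimethoxytoluene.

**Step 2**
Reactants: 2 2-(6-bromo-2,3-dimethoxyphenyl)acetic acid
Product: 5 methyl 2-(6-bromo-2,3-dimethoxyphenyl)-2-methylpropanoate, via methyl ester 3 (not isolated), via monomethylated ester 4 (not isolated)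
Conditions: NaH (4 equiv), MeI (5 equiv), DMF, 0 °C to 40 °C
Reagents that add atoms: iodomethane, CI
Why: Exhaustive methylation: the sodium carboxylate is O-alkylated to 3, and two successive ester enolate C-alkylations via 4 then stop at the quaternary carbon because no α-hydrogen is left.

**Step 3**
Reactants: 5 methyl 2-(6-bromo-2,3-dimethoxyphenyl)-2-methylpropanoate
Product: 6 methyl (S)-4,5-dimethoxy-7-methylbicyclo[4.2.0]octa-1,3,5-triene-7-carboxylate
Conditions: Pd(OAc)2 (10 mol%), (S)-4-tert-butyl-4,5-dihydro-3H-dinaphtho[2,1-c:1',2'-e]phosphepine (20 mol%), K2CO3 (1.5 equiv), DMF, 130–140 °C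
Reagents that add atoms: none
Why: Proposed new method: zerovalent palladium carrying the bulky, electron-rich chiral phosphepine adds oxidatively to the C1'–Br bond, carbonate-assisted concerted metalation–deprotonation of one of the two enantiotopic methyl groups gives the five-membered palladacycle (Pd, C1', C2', C3, C9), and C(sp2)–C(sp3) reductive elimination forms C9–C1' and returns zerovalent palladium. The closest known reaction type is the racemic Pd(OAc)2/P(tBu)3-catalysed methyl C–H arylation of 2-(2-bromoaryl)-2-methylpropanoates to benzocyclobutenes, taken together with the enantioselective C(sp3)–H arylations that give five-membered rings with chiral phosphepine or carbene ligands; asymmetric induction in the four-membered closure is the new element. Ring D closes by ring-contracting reductive elimination from the five-membered palladacycle, formally a 4-exo attack of the metalated methyl carbon on arene carbon C1'. The C3 stereocentre is set under catalyst control in the metalation step, where the chiral ligand must tell one methyl group from its mirror-image twin by reading the ester against the other methyl. The step needs enantiotopic-group selectivity and reductive elimination faster than protodepalladation; the quaternary benzylic carbon offers no β-hydrogen and presses both methyl groups against palladium, the C3' methoxy group blocks the second ortho position so that a 1,4-palladium shift cannot give a regioisomer, and the methoxy group para to bromine matches the substitution pattern that the racemic reaction favours.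

**Step 4**
Reactants: 6 methyl (S)-4,5-dimethoxy-7-methylbicyclo[4.2.0]octa-1,3,5-triene-7-carboxylate
Product: 7 (S)-4,5-dimethoxy-7-methylbicyclo[4.2.0]octa-1,3,5-triene-7-carboxylic acid
Conditions: KOH, MeOH/H2O, 80 °C; then aq. HCl
Reagents that add atoms: potassium hydroxide, [K+].[OH-]
Why: Saponification of the hindered ester needs heat but cannot affect C3, which carries no α-hydrogen and so cannot epimerise.

**Step 5**
Reactants: 7 (S)-4,5-dimethoxy-7-methylbicyclo[4.2.0]octa-1,3,5-triene-7-carboxylic acid
Product: 8 (S)-4,5-dimethoxyspiro[bicyclo[4.2.0]octa-1,3,5-triene-7,3'-oxetan]-2'-one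
Conditions: PdCl2(CH3CN)2 (10 mol%), N-acetyl-β-alanine (20 mol%), CsHCO3 (0.5 equiv), tBuOOH (70% aq., 2 equiv), (CF3)2CHOH, 60 °C
Reagents that add atoms: none
Why: Palladium-catalysed β-C–H lactonisation of an α-quaternary acid: the carboxylate directs divalent palladium to the only methyl group, tert-butyl hydroperoxide oxidises the palladacycle to tetravalent palladium, and C–O reductive elimination gives the β-lactone, while ring B has no free position ortho to C2' and the C9 methylene could only lead to an impossibly strained fused lactone.

**Step 6**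
Reactants: 8 (S)-4,5-dimethoxyspiro[bicyclo[4.2.0]octa-1,3,5-triene-7,3'-oxetan]-2'-one; 9 3,5-dimethoxyphenol
Product: 10 (S)-7-[(3,5-dimethoxyphenoxy)methyl]-4,5-dimethoxybicyclo[4.2.0]octa-1,3,5-triene-7-carboxylic acid
Conditions: Cs2CO3 (1.2 equiv), DMF, 60 °C; then aq. HCl
Reagents that add atoms: none
Why: Strain-driven SN2 opening of the β-lactone at its CH2 carbon by the phenoxide (alkyl–oxygen cleavage, as in the classical phenoxide openings of β-propiolactone and pivalolactone) should give the carboxylate irreversibly, whereas attack at the acyl carbon would only give an aryl ester that recloses to the lactone; C3 is not involved.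

**Step 7**
Reactants: 10 (S)-7-[(3,5-dimethoxyphenoxy)methyl]-4,5-dimethoxybicyclo[4.2.0]octa-1,3,5-triene-7-carboxylic acid
Product: 12 (S)-4,5,5',7'-tetramethoxyspiro[bicyclo[4.2.0]octa-1,3,5-triene-7,3'-chroman]-4'-one (target, CNP0192565.1), via mixed trifluoroacetic anhydride 11 (not isolated)
Conditions: (CF3CO)2O (1.2 equiv), CH2Cl2, 0 °C to rt
Reagents that add atoms: none
Why: Intramolecular Friedel–Crafts acylation through the mixed anhydride 11 should close the six-membered ring C at either of the two equivalent positions ortho to the ether oxygen of ring A, which three oxygen substituents activate, and without a Lewis acid the methoxy groups and the cyclobutene should survive.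

**Compound list**

1 | 2-(2,3-dimethoxyphenyl)acetic acid | COc1cccc(CC(=O)O)c1OC | starting material
2 | 2-(6-bromo-2,3-dimethoxyphenyl)acetic acid | COc1ccc(Br)c(CC(=O)O)c1OC | intermediate
3 | methyl 2-(6-bromo-2,3-dimethoxyphenyl)acetate (not isolated) | COC(=O)Cc1c(Br)ccc(OC)c1OC | intermediate
4 | methyl 2-(6-bromo-2,3-dimethoxyphenyl)propanoate, racemic (not isolated) | COC(=O)C(C)c1c(Br)ccc(OC)c1OC | intermediate
5 | methyl 2-(6-bromo-2,3-dimethoxyphenyl)-2-methylpropanoate | COC(=O)C(C)(C)c1c(Br)ccc(OC)c1OC | intermediate
6 | methyl (S)-4,5-dimethoxy-7-methylbicyclo[4.2.0]octa-1,3,5-triene-7-carboxylate | C[C@@]1(Cc2ccc(OC)c(OC)c21)C(=O)OC | intermediate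
7 | (S)-4,5-dimethoxy-7-methylbicyclo[4.2.0]octa-1,3,5-triene-7-carboxylic acid | C[C@@]1(Cc2ccc(OC)c(OC)c21)C(=O)O | intermediate
8 | (S)-4,5-dimethoxyspiro[bicyclo[4.2.0]octa-1,3,5-triene-7,3'-oxetan]-2'-one | O1C[C@@]2(Cc3ccc(OC)c(OC)c32)C1=O | intermediate
9 | 3,5-dimethoxyphenol | COc1cc(O)cc(OC)c1 | starting material
10 | (S)-7-[(3,5-dimethoxyphenoxy)methyl]-4,5-dimethoxybicyclo[4.2.0]octa-1,3,5-triene-7-carboxylic acid | COc1cc(OC)cc(OC[C@@]2(Cc3ccc(OC)c(OC)c32)C(=O)O)c1 | intermediate
11 | (S)-7-[(3,5-dimethoxyphenoxy)methyl]-4,5-dimethoxybicyclo[4.2.0]octa-1,3,5-triene-7-carboxylic trifluoroacetic anhydride (not isolated) | COc1cc(OC)cc(OC[C@@]2(Cc3ccc(OC)c(OC)c32)C(=O)OC(=O)C(F)(F)F)c1 | intermediate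
12 | (S)-4,5,5',7'-tetramethoxyspiro[bicyclo[4.2.0]octa-1,3,5-triene-7,3'-chroman]-4'-one | COc1cc(OC)c2c(c1)OC[C@@]1(Cc3ccc(OC)c(OC)c31)C2=O | target

**Step count**

Total step count: 7.
Longest linear sequence: 7 steps (1 to 12); phenol 9 enters in step 6.

**Steps most likely to fail**

Step 3 (Proposed new method). The ligand may discriminate poorly between the two methyl groups at the temperature that the four-membered closure demands. Protodepalladation to the debrominated ester may also outrun reductive elimination with a ligand less bulky than P(tBu)3. The fallback sets out from 5 and uses the known racemic closure, Pd(OAc)2/P(tBu)3·HBF4, K2CO3, DMF, 140 °C, to give racemic methyl 4,5-dimethoxy-7-methylbicyclo[4.2.0]octa-1,3,5-triene-7-carboxylate F1. Saponification with KOH in aqueous MeOH would give racemic 4,5-dimethoxy-7-methylbicyclo[4.2.0]octa-1,3,5-triene-7-carboxylic acid F2. Classical resolution by crystallisation with one antipode of 1-phenylethylamine, whichever gives the less soluble salt with the (S)-acid, should deposit 1-phenylethylammonium (S)-4,5-dimethoxy-7-methylbicyclo[4.2.0]octa-1,3,5-triene-7-carboxylate F3 and leave the diastereomeric 1-phenylethylammonium (R)-4,5-dimethoxy-7-methylbicyclo[4.2.0]octa-1,3,5-triene-7-carboxylate F4 in the mother liquor. Aqueous HCl would free the acid from F3, and the route is rejoined at 7, so that step 4 is not needed.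

Step 5. C–O reductive elimination to the strained spiro lactone may be slow, which would leave the palladacycle and the peroxide time to oxidise the benzylic C9 methylene or the electron-rich ring B. The fallback sets out from 7 and forms the C–O bond in an open-chain product. Acid-directed β-C–H acetoxylation with Pd(OAc)2, N-acetyl-β-alanine, PhI(OAc)2 and Ac2O in (CF3)2CHOH would give (S)-7-(acetoxymethyl)-4,5-dimethoxybicyclo[4.2.0]octa-1,3,5-triene-7-carboxylic acid F5. Aqueous LiOH followed by acidification would give (S)-7-(hydroxymethyl)-4,5-dimethoxybicyclo[4.2.0]octa-1,3,5-triene-7-carboxylic acid F6. Lactonisation by carboxyl activation with benzenesulfonyl chloride in pyridine at 0 °C then closes the ring, and the route is rejoined at 8.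

Step 6. The ambident phenoxide may alkylate through a ring carbon, and substitution at the neopentyl-type CH2 may be so slow that adventitious water opens the lactone first. The fallback sets out from 8 and uses the opposite regiochemistry of opening. K2CO3 in MeOH at 0 °C cleaves the acyl–oxygen bond to give methyl (S)-7-(hydroxymethyl)-4,5-dimethoxybicyclo[4.2.0]octa-1,3,5-triene-7-carboxylate F7. A Mitsunobu etherification with 9 (PPh3, DIAD, toluene, 80 °C), a coupling well used for 3-hydroxy-2,2-disubstituted propanoates, would give methyl (S)-7-[(3,5-dimethoxyphenoxy)methyl]-4,5-dimethoxybicyclo[4.2.0]octa-1,3,5-triene-7-carboxylate F8. Saponification with KOH in aqueous MeOH and acidification rejoin the route at 10.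

**Further compounds**

F1 | step 3 | methyl 4,5-dimethoxy-7-methylbicyclo[4.2.0]octa-1,3,5-triene-7-carboxylate, racemic | CC1(Cc2ccc(OC)c(OC)c21)C(=O)OC
F2 | step 3 | 4,5-dimethoxy-7-methylbicyclo[4.2.0]octa-1,3,5-triene-7-carboxylic acid, racemic | CC1(Cc2ccc(OC)c(OC)c21)C(=O)O
F3 | step 3 | 1-phenylethylammonium (S)-4,5-dimethoxy-7-methylbicyclo[4.2.0]octa-1,3,5-triene-7-carboxylate (the SMILES of F3 and F4 omit the configuration of the amine) | C[C@@]1(Cc2ccc(OC)c(OC)c21)C(=O)[O-].CC([NH3+])c1ccccc1
F4 | step 3 | 1-phenylethylammonium (R)-4,5-dimethoxy-7-methylbicyclo[4.2.0]octa-1,3,5-triene-7-carboxylate | C[C@]1(Cc2ccc(OC)c(OC)c21)C(=O)[O-].CC([NH3+])c1ccccc1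
F5 | step 5 | (S)-7-(acetoxymethyl)-4,5-dimethoxybicyclo[4.2.0]octa-1,3,5-triene-7-carboxylic acid | CC(=O)OC[C@@]1(Cc2ccc(OC)c(OC)c21)C(=O)O
F6 | step 5 | (S)-7-(hydroxymethyl)-4,5-dimethoxybicyclo[4.2.0]octa-1,3,5-triene-7-carboxylic acid | OC[C@@]1(Cc2ccc(OC)c(OC)c21)C(=O)O
F7 | step 6 | methyl (S)-7-(hydroxymethyl)-4,5-dimethoxybicyclo[4.2.0]octa-1,3,5-triene-7-carboxylate | OC[C@@]1(Cc2ccc(OC)c(OC)c21)C(=O)OC
F8 | step 6 | methyl (S)-7-[(3,5-dimethoxyphenoxy)methyl]-4,5-dimethoxybicyclo[4.2.0]octa-1,3,5-triene-7-carboxylate | COc1cc(OC)cc(OC[C@@]2(Cc3ccc(OC)c(OC)c32)C(=O)OC)c1
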